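**Retrosynthetic overview**
1. Target ⇒ penta-O-MOM-(−)-epigallocatechin + O-acetylferulic acid. The ester is made first, and all MOM groups and the acetate are then removed in one acid methanolysis.
2. cis-(2R,3R)-Flavan-3-ol ⇒ racemic flavan-3-one. A transfer hydrogenation run as a dynamic kinetic resolution sets C2 and C3 together.
3. Flavan-3-one ⇒ 3,4-epoxyflavan by Meinwald rearrangement. All epoxide stereoisomers converge on the one ketone.
4. 3,4-Epoxyflavan ⇒ A-ring o-hydroxybenzaldehyde + B-ring (E)-styryl(diphenyl)sulfonium salt. O1–C2, C3–C4 and C3–O form in one flask, and the aldehyde oxygen becomes O-3.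
5. Ring order: the three benzene rings are bought. The pyran C ring and an oxirane close together in step 5, and the oxirane is opened in step 6.

For the non-conjugated ketone 10, the TsDPEN catalyst is used as the enantiomer that delivers the 3R alcohol, with the bulky C2 flank assumed to be turned away from the η6-arene. The measured sense decides between the two equally available catalyst enantiomers.

**Step 1**
Reactants: 1 2,4,6-trihydroxybenzaldehyde
Product: 2 2-hydroxy-4,6-bis(methoxymethoxy)benzaldehyde
Conditions: MOMCl (2.1 equiv), K2CO3, acetone, 0 °C → rt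
Reagents that add atoms: chloromethyl methyl ether, COCCl
Why: Williamson-type O-alkylation in which the 4-OH and one of the two equivalent ortho-OH groups react, while the last ortho-OH is hydrogen-bonded to the aldehyde and stays free as the nucleophile for step 5; no stereocentre is formed.

**Step 2**
Reactants: 3 3,4,5-trihydroxybenzaldehyde
Product: 4 3,4,5-tris(methoxymethoxy)benzaldehyde
Conditions: MOMCl (3.6 equiv), K2CO3, acetone, N2, 0 °C → rt
Reagents that add atoms: chloromethyl methyl ether, COCCl
Why: Exhaustive Williamson-type MOM protection, chosen because MOM tolerates ylides, carbonate and formate/amine and, unlike silyl or acyl groups, cannot migrate to an alkoxide later; no stereocentre is formed.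

**Step 3**
Reactants: 4 3,4,5-tris(methoxymethoxy)benzaldehyde
Product: 5 3,4,5-tris(methoxymethoxy)styrene
Conditions: MePPh3Br, KOtBu, THF, 0 °C → rt
Reagents that add atoms: methyltriphenylphosphonium bromide, C[P+](c1ccccc1)(c1ccccc1)c1ccccc1.[Br-]
Why: Wittig methylenation of an unhindered aromatic aldehyde, to which MOM ethers are inert; no stereocentre is formed.

**Step 4**
Reactants: 5 3,4,5-tris(methoxymethoxy)styrene
Product: 6 (E)-diphenyl{2-[3,4,5-tris(methoxymethoxy)phenyl]ethenyl}sulfonium triflate
Conditions: Ph2SO, Tf2O, CH2Cl2, −78 °C; then 5 and powdered K2CO3, −78 → 0 °C; precipitate with Et2O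
Reagents that add atoms: diphenyl sulfoxide, O=S(c1ccccc1)c1ccccc1; triflic anhydride (supplies the counter-ion), O=S(=O)(OS(=O)(=O)C(F)(F)F)C(F)(F)F
Why: Interrupted-Pummerer-type electrophilic addition–elimination in which the activated sulfoxide adds to the terminal alkene carbon and the p-alkoxy-stabilised benzylic cation loses a proton to give the more stable E-alkenylsulfonium salt.

**Step 5 (key step)**
Reactants: 2 2-hydroxy-4,6-bis(methoxymethoxy)benzaldehyde; 6 (E)-diphenyl{2-[3,4,5-tris(methoxymethoxy)phenyl]ethenyl}sulfonium triflate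
Product: 9 rac-3,4-epoxy-5,7-bis(methoxymethoxy)-2-[3,4,5-tris(methoxymethoxy)phenyl]chroman (cis-fused oxirane; mixture of C2 epimers), via sulfonium ylide 7 (not isolated), via sulfonium betaine 8 (not isolated)
Conditions: Cs2CO3 (2 equiv), 4 Å MS, MeCN–CH2Cl2, 0 °C → rt; filter through basic alumina and use directly
Reagents that add atoms: none
Why: Proposed new method: the phenoxide of 2 adds to the β-carbon of 6 (oxa-Michael) to give ylide 7, which attacks the neighbouring aldehyde in a six-membered closure to betaine 8, whose anti alkoxide expels Ph2S, so the pyran and the oxirane close in one operation; the closest known reaction type is the vinylsulfonium epoxide annulation of amino- or hydroxy-carbonyl compounds (tandem Michael/Johnson–Corey–Chaykovsky), which also works with β-substituted vinylsulfonium salts, and the three new stereocentres are racemic and not relied on because step 6 erases C3/C4 and equilibrates C2.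

**Step 6**
Reactants: 9 rac-3,4-epoxy-5,7-bis(methoxymethoxy)-2-[3,4,5-tris(methoxymethoxy)phenyl]chroman
Product: 11 (2R,3R)-5,7-bis(methoxymethoxy)-2-[3,4,5-tris(methoxymethoxy)phenyl]chroman-3-ol (penta-O-MOM-(−)-epigallocatechin), via flavan-3-one 10 (not isolated)
Conditions: InCl3 (5 mol %), THF, rt, 15 min; then Et3N/HCO2H (3:2), RuCl(TsDPEN)(p-cymene) (2 mol %, antipode giving 2R,3R), 30 °C, N2
Reagents that add atoms: none
Why: A Meinwald rearrangement (C4–O ionisation driven by the 5,7-dioxygenated ring, then a 1,2-H shift) funnels every epoxide isomer into ketone 10, whose C2–H (α-keto, benzylic, α-oxy) epimerises quickly under Et3N, so the Noyori–Ikariya transfer hydrogenation runs as a dynamic kinetic resolution in which the catalyst selects the (2R)-ketone and delivers hydride equatorially to give the axial 3-OH cis to the equatorial aryl group, which fixes C2 (R) and C3 (R) together, as in the known cis-selective resolutions of 2-aryl- and 2-alkoxycycloalkanones and isoflavanones.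

**Step 7**
Reactants: 11 penta-O-MOM-(−)-epigallocatechin; 12 (E)-4-acetoxy-3-methoxycinnamic acid (O-acetylferulic acid, commercial)
Product: 13 (2R,3R)-5,7-bis(methoxymethoxy)-2-[3,4,5-tris(methoxymethoxy)phenyl]chroman-3-yl (E)-3-(4-acetoxy-3-methoxyphenyl)acrylate
Conditions: DCC, DMAP (0.3 equiv), CH2Cl2, 0 °C → rt
Reagents that add atoms: none
Why: Steglich esterification at the only free hydroxyl, in which the C3–O bond is never broken, so C2 and C3 are retained and the E-alkene is untouched.

**Step 8**
Reactants: 13 protected ferulate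
Product: 14 epigallocatechin-3-O-ferulate, (2R,3R)
Conditions: HCl (1.25 M in MeOH), Ar, 35–40 °C
Reagents that add atoms: none
Why: Acid-catalysed acetal exchange and transesterification in which aryl MOM ethers and the aryl acetate solvolyse far faster than the hindered, conjugated secondary alkyl ester, MeOH traps the MOM cation as dimethoxymethane, and flavan-3-ols hold their C2 configuration in dilute acid.

**Compound list**
1 | 2,4,6-trihydroxybenzaldehyde | O=Cc1c(O)cc(O)cc1O | starting material
2 | 2-hydroxy-4,6-bis(methoxymethoxy)benzaldehyde | O=Cc1c(O)cc(OCOC)cc1OCOC | intermediate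
3 | 3,4,5-trihydroxybenzaldehyde | O=Cc1cc(O)c(O)c(O)c1 | starting material
4 | 3,4,5-tris(methoxymethoxy)benzaldehyde | O=Cc1cc(OCOC)c(OCOC)c(OCOC)c1 | intermediate
5 | 3,4,5-tris(methoxymethoxy)styrene | C=Cc1cc(OCOC)c(OCOC)c(OCOC)c1 | intermediate
6 | (E)-diphenyl{2-[3,4,5-tris(methoxymethoxy)phenyl]ethenyl}sulfonium triflate | COCOc1cc(/C=C/[S+](c2ccccc2)c2ccccc2)cc(OCOC)c1OCOC.[O-]S(=O)(=O)C(F)(F)F | intermediate
7 | sulfonium ylide from oxa-Michael addition (racemic, not isolated) | O=Cc1c(OCOC)cc(OCOC)cc1OC([CH-][S+](c1ccccc1)c1ccccc1)c1cc(OCOC)c(OCOC)c(OCOC)c1 | intermediate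
8 | 3-(diphenylsulfonio)chroman-4-olate betaine (racemic, not isolated) | [O-]C1c2c(OCOC)cc(OCOC)cc2OC(c2cc(OCOC)c(OCOC)c(OCOC)c2)C1[S+](c1ccccc1)c1ccccc1 | intermediate
9 | rac-3,4-epoxy-5,7-bis(methoxymethoxy)-2-[3,4,5-tris(methoxymethoxy)phenyl]chroman (no configuration defined) | COCOc1cc(OCOC)c2C3OC3C(Oc2c1)c1cc(OCOC)c(OCOC)c(OCOC)c1 | intermediate
10 | rac-5,7-bis(methoxymethoxy)-2-[3,4,5-tris(methoxymethoxy)phenyl]chroman-3-one (C2 labile, not isolated) | COCOc1cc(OCOC)c2CC(=O)C(Oc2c1)c1cc(OCOC)c(OCOC)c(OCOC)c1 | intermediate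
11 | (2R,3R)-5,7-bis(methoxymethoxy)-2-[3,4,5-tris(methoxymethoxy)phenyl]chroman-3-ol | O[C@@H]1Cc2c(OCOC)cc(OCOC)cc2O[C@@H]1c1cc(OCOC)c(OCOC)c(OCOC)c1 | intermediate
12 | (E)-4-acetoxy-3-methoxycinnamic acid | COc1cc(/C=C/C(=O)O)ccc1OC(C)=O | starting material
13 | (2R,3R)-penta-O-MOM-epigallocatechin 3-O-(4-O-acetylferulate) | COc1cc(/C=C/C(=O)O[C@@H]2Cc3c(OCOC)cc(OCOC)cc3O[C@@H]2c2cc(OCOC)c(OCOC)c(OCOC)c2)ccc1OC(C)=O | intermediate
14 | epigallocatechin-3-O-ferulate | COc1cc(/C=C/C(=O)O[C@@H]2Cc3c(O)cc(O)cc3O[C@@H]2c2cc(O)c(O)c(O)c2)ccc1O | target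

**Totals**
Total steps: 8. Longest linear sequence: 7 (steps 2 → 3 → 4 → 5 → 6 → 7 → 8).

**Steps most likely to fail**

*Step 5.* The donor-substituted styryl salt may be a poor Michael acceptor. The protonated adduct may also lose Ph2S by E2 to give the α-aryloxystyrene. The fallback sets out from 4 and returns at 10. Ethynylmagnesium bromide is added to 4 to give 1-[3,4,5-tris(methoxymethoxy)phenyl]prop-2-yn-1-ol F1. This is coupled under Mitsunobu conditions (PPh3, DIAD) with 3,5-bis(methoxymethoxy)phenol F2, made from phloroglucinol and 2 equiv MOMCl. The product is 1-{1-[3,5-bis(methoxymethoxy)phenoxy]prop-2-yn-1-yl}-3,4,5-tris(methoxymethoxy)benzene F3. Gold(I)-catalysed alkyne oxidation (bulky phosphine, 2,6-dichloropyridine N-oxide) generates the α-oxo gold carbene, which closes onto the ortho carbon of the A ring to give ketone 10. The route continues with the hydrogenation half of step 6.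

*Step 6.* C2 epimerisation may be too slow, or facial discrimination on a non-conjugated ketone may be too low. The fallback sets out from 10, isolated after the InCl3 stage, and returns at 11. Reagent-controlled reduction of racemic 10 with (S)-Me-CBS/BH3·SMe2 fixes 3R in both ketone enantiomers on steric grounds. It gives 11 together with (2S,3R)-5,7-bis(methoxymethoxy)-2-[3,4,5-tris(methoxymethoxy)phenyl]chroman-3-ol F4. The two diastereomers are separated on silica. F4 is re-oxidised with Dess–Martin periodinane to 10 and recycled.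

*Step 4.* Triflic acid may strip MOM groups or oligomerise the electron-rich styrene, and ring attack may compete. The fallback sets out from 5 and 2 and returns at 9 through 7. It forms the O1–C2 bond first and the sulfonium last. NBS in aqueous THF converts 5 into 2-bromo-1-[3,4,5-tris(methoxymethoxy)phenyl]ethanol F5. Mitsunobu coupling of F5 with the acidic phenol 2 gives 2-{2-bromo-1-[3,4,5-tris(methoxymethoxy)phenyl]ethoxy}-4,6-bis(methoxymethoxy)benzaldehyde F6. S-Alkylation of Ph2S with F6 and AgOTf gives {2-[2-formyl-3,5-bis(methoxymethoxy)phenoxy]-2-[3,4,5-tris(methoxymethoxy)phenyl]ethyl}diphenylsulfonium triflate F7, the conjugate acid of 7. Cs2CO3 then deprotonates F7 to 7, which closes to 9 as in step 5.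

**Further compounds**
F1 | step 5 | 1-[3,4,5-tris(methoxymethoxy)phenyl]prop-2-yn-1-ol (racemic) | C#CC(O)c1cc(OCOC)c(OCOC)c(OCOC)c1
F2 | step 5 | 3,5-bis(methoxymethoxy)phenol | Oc1cc(OCOC)cc(OCOC)c1
F3 | step 5 | 1-{1-[3,5-bis(methoxymethoxy)phenoxy]prop-2-yn-1-yl}-3,4,5-tris(methoxymethoxy)benzene (racemic) | C#CC(Oc1cc(OCOC)cc(OCOC)c1)c1cc(OCOC)c(OCOC)c(OCOC)c1
F4 | step 6 | (2S,3R)-5,7-bis(methoxymethoxy)-2-[3,4,5-tris(methoxymethoxy)phenyl]chroman-3-ol | O[C@@H]1Cc2c(OCOC)cc(OCOC)cc2O[C@H]1c1cc(OCOC)c(OCOC)c(OCOC)c1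
F5 | step 4 | 2-bromo-1-[3,4,5-tris(methoxymethoxy)phenyl]ethanol (racemic) | OC(CBr)c1cc(OCOC)c(OCOC)c(OCOC)c1
F6 | step 4 | 2-{2-bromo-1-[3,4,5-tris(methoxymethoxy)phenyl]ethoxy}-4,6-bis(methoxymethoxy)benzaldehyde (racemic) | O=Cc1c(OCOC)cc(OCOC)cc1OC(CBr)c1cc(OCOC)c(OCOC)c(OCOC)c1
F7 | step 4 | {2-[2-formyl-3,5-bis(methoxymethoxy)phenoxy]-2-[3,4,5-tris(methoxymethoxy)phenyl]ethyl}diphenylsulfonium triflate (racemic) | O=Cc1c(OCOC)cc(OCOC)cc1OC(C[S+](c1ccccc1)c1ccccc1)c1cc(OCOC)c(OCOC)c(OCOC)c1.[O-]S(=O)(=O)C(F)(F)F
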